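## Retrosynthetic overview

1. In unit A the pyranone atoms O1, C2, C3 and C4 (with the 4-methoxyphenethyl chain on C2) touch the carbocycle only at the C4a=C8a double bond. They are therefore removed in one piece as an acylketene, leaving a C8a ketone with a C4a methylene, used as its trimethylsilyl enol ether. This pyranone is the last ring formed.
2. The dioxepine-bridged ketone is opened at the C5–O–C7' bond: intramolecular Mitsunobu inversion of a 5-hydroxycyclohexanone by the 7'-phenol of chromone B.
3. The carbocycle comes from D-glucose by Ferrier carbocyclization (sugar C1–C4 become C5–C8, sugar C5 becomes C8a, sugar C6 becomes C4a). All four stereocentres are sugar-derived or set by the sugar.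
4. The C7–O–C6' ether is made first, by palladium-catalysed O-arylation of diacetone glucose O3 with 6-bromochromone B, itself from 5'-bromo-2',4'-dihydroxyacetophenone.
5. Ring order: pyranone of chromone B, cyclohexanone ring A, dioxepine, pyranone of unit A; then desilylation.

Key step: step 13

Remarks on the chemistry:
- Step 4 should give the methyl α-pyranoside with some β-anomer. The α-anomer is drawn; the β-anomer converges in step 8, where the anomeric carbon becomes the C5 carbinol.
- Ring A carbons are numbered as in the target (C4a, C5–C8, C8a); chromone B carries primed numbers. ArB(OBn) = 7-benzyloxy-4-oxo-2-(2-phenylethyl)-4H-chromen-6-yl. TBS = tert-butyldimethylsilyl.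

## Route

Step 1
Reactants: 1 5'-bromo-2',4'-dihydroxyacetophenone
Product: 2 4'-benzyloxy-5'-bromo-2'-hydroxyacetophenone
Conditions: BnBr (1.05 equiv), K2CO3, acetone, reflux
Reagents that add atoms: benzyl bromide, BrCc1ccccc1
Why: Williamson etherification; the 2'-OH is held in a hydrogen bond to the acetyl oxygen, so the free and more acidic 4'-OH should be alkylated selectively.

Step 2
Reactants: 2 4'-benzyloxy-5'-bromo-2'-hydroxyacetophenone; 3 ethyl 3-phenylpropanoate
Product: 5 7-benzyloxy-6-bromo-2-(2-phenylethyl)-4H-chromen-4-one, via aryl 1,3-diketone 4 (not isolated)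
Conditions: NaH (4 equiv), THF, reflux; then HCl, MeOH, 60 °C
Reagents that add atoms: none
Why: Crossed Claisen condensation of the acetophenone enolate with the ester, then acid-catalysed cyclodehydration of the o-hydroxyaryl diketone, the standard entry to 2-(2-phenylethyl)chromones; aryl bromide and benzyl ether tolerate both stages.

Step 3
Reactants: 5 7-benzyloxy-6-bromo-2-(2-phenylethyl)-4H-chromen-4-one; 6 1,2:5,6-di-O-isopropylidene-α-D-glucofuranose (2 equiv)
Product: 7 3-O-[ArB(OBn)]-1,2:5,6-di-O-isopropylidene-α-D-glucofuranose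
Conditions: [Pd(allyl)Cl]2 (cat.), RockPhos, Cs2CO3, toluene, 90 °C
Reagents that add atoms: none
Why: Palladium-catalysed C–O cross-coupling (Buchwald–Hartwig etherification) of a secondary alcohol with an aryl bromide; the bulky di-tert-butyl biarylphosphine and the ortho benzyloxy group favour C–O reductive elimination over β-hydride elimination, and the sugar C3–O bond is untouched, so its configuration is retained.

Step 4
Reactants: 7 3-O-[ArB(OBn)]-1,2:5,6-di-O-isopropylidene-α-D-glucofuranose
Product: 8 methyl 3-O-[ArB(OBn)]-α-D-glucopyranoside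
Conditions: HCl (0.5 M) in MeOH containing about 1% water, 60 °C
Reagents that add atoms: methanol, CO
Why: Acid removes both acetonides and Fischer glycosidation under thermodynamic control gives the methyl pyranoside, α favoured by the anomeric effect; aryl ether, benzyl ether and chromone are acid-stable.

Step 5
Reactants: 8 methyl 3-O-[ArB(OBn)]-α-D-glucopyranoside
Product: 9 methyl 3-O-[ArB(OBn)]-6-deoxy-6-iodo-α-D-glucopyranoside
Conditions: I2, PPh3, imidazole, THF, 60 °C
Reagents that add atoms: iodine, II
Why: Garegg–Samuelsson (Appel-type) iodination, selective for the unhindered primary 6-OH over the secondary 2- and 4-OH.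

Step 6
Reactants: 9 methyl 3-O-[ArB(OBn)]-6-deoxy-6-iodo-α-D-glucopyranoside
Product: 10 methyl 3-O-[ArB(OBn)]-2,4-bis-O-TBS-6-deoxy-6-iodo-α-D-glucopyranoside
Conditions: TBSOTf (3 equiv), 2,6-lutidine, CH2Cl2, 0 °C to rt
Reagents that add atoms: tert-butyldimethylsilyl triflate, CC(C)(C)[Si](C)(C)OS(=O)(=O)C(F)(F)F
Why: Silyl triflate with lutidine silylates hindered secondary alcohols; the two silyl ethers (the later 6- and 8-O-TBS groups) should last until the final fluoride step.

Step 7
Reactants: 10 methyl 3-O-[ArB(OBn)]-2,4-bis-O-TBS-6-deoxy-6-iodo-α-D-glucopyranoside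
Product: 11 methyl 3-O-[ArB(OBn)]-2,4-bis-O-TBS-6-deoxy-α-D-xylo-hex-5-enopyranoside
Conditions: DBU, THF, reflux
Reagents that add atoms: none
Why: E2 dehydroiodination of the primary iodide across C5–C6 gives the exocyclic enol ether required for carbocyclization; the amidine base is too weak to affect the chromone or the silyl ethers.

Step 8
Reactants: 11 methyl 3-O-[ArB(OBn)]-2,4-bis-O-TBS-6-deoxy-α-D-xylo-hex-5-enopyranoside
Product: 12 7-O-[ArB(OBn)]-6,8-bis-O-TBS-5-hydroxycyclohexanone (C8a ketone, C4a methylene; 5-OH cis to 6-OTBS and trans to the 7-aryloxy group)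
Conditions: Hg(OCOCF3)2 (10 mol %), acetone–H2O 4:1, rt
Reagents that add atoms: water, O
Why: Ferrier carbocyclization: divalent mercury hydroxymercurates the enol ether, loss of methanol unmasks a C1 aldehyde and C5 ketone, and intramolecular aldol closes the cyclohexanone; the new C5 carbinol is expected mainly trans to the C7 oxygen (the usual outcome for gluco substrates), while C6, C7 and C8 come unchanged from sugar C2, C3 and C4.

Step 9
Reactants: 12 7-O-[ArB(OBn)]-6,8-bis-O-TBS-5-hydroxycyclohexanone
Product: 13 7-O-[7-hydroxy-4-oxo-2-(2-phenylethyl)-4H-chromen-6-yl]-6,8-bis-O-TBS-5-hydroxycyclohexanone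
Conditions: H2 (1 atm), Pd/C, EtOAc, rt
Reagents that add atoms: none
Why: Hydrogenolysis of the aryl benzyl ether is fast at 1 atm, conditions under which the chromone C2'=C3' bond, the ketone, the aryl alkyl ether and the silyl ethers should not be reduced.

Step 10
Reactants: 13 7-O-[7-hydroxy-4-oxo-2-(2-phenylethyl)-4H-chromen-6-yl]-6,8-bis-O-TBS-5-hydroxycyclohexanone
Product: 14 6,8-bis-O-TBS dioxepine-bridged ketone carrying chromone B (C5–O–C7' and C7–O–C6' cis-diaxial bridge, C8a ketone, C4a methylene)
Conditions: PPh3, DIAD, toluene (0.005 M), 0 °C to rt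
Reagents that add atoms: none
Why: Intramolecular Mitsunobu etherification: the acidic 7'-hydroxychromone (pKa near 7.5) keeps the medium non-basic and its phenoxide displaces the activated C5 oxygen by SN2 with inversion, converting the 5,7-trans hydroxy ketone into the 5,7-cis bridge and closing the seven-membered dioxepine (7-exo-tet) at high dilution; the bulky trans-vicinal silyl ethers favour the ring-flipped chair that holds the C7 aryloxy arm axial over C5.

Step 11
Reactants: 15 2,2,6-trimethyl-4H-1,3-dioxin-4-one; 16 4-methoxybenzyl chloride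
Product: 18 2,2-dimethyl-6-[2-(4-methoxyphenyl)ethyl]-4H-1,3-dioxin-4-one, via lithium dienolate 17 (not isolated)
Conditions: LiN(iPr)2 (LDA), THF–DMPU, −78 °C; then 16, −78 to −30 °C
Reagents that add atoms: none
Why: γ-Deprotonation gives the extended lithium dienolate, which the reactive benzylic chloride alkylates at the exocyclic γ-carbon (vinylogous enolate alkylation), turning the 6-methyl group into the 2-arylethyl chain.

Step 12
Reactants: 14 6,8-bis-O-TBS dioxepine-bridged ketone carrying chromone B
Product: 20 trimethylsilyl enol ether (C4a=C8a) of bridged ketone 14, via lithium enolate 19 (not isolated)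
Conditions: TMSCl (3 equiv), THF, −78 °C; LiN(iPr)2 (LDA, 1.2 equiv) added dropwise; Et3N, pentane, filtration; used crude
Reagents that add atoms: chlorotrimethylsilane, C[Si](C)(C)Cl
Why: Kinetic deprotonation with in-situ silyl capture (Corey internal quench): the amide removes the axial C4a methylene proton and not the hindered, equatorial C8 methine bearing the silyloxy group, and silylation at −78 °C should outrun expulsion of the C5 aryloxide; with only a slight excess of base the more acidic ketone is metalated ahead of the side-chain CH2 of chromone B.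

Step 13
Reactants: 20 trimethylsilyl enol ether (C4a=C8a) of bridged ketone 14; 18 2,2-dimethyl-6-[2-(4-methoxyphenyl)ethyl]-4H-1,3-dioxin-4-one (3 equiv)
Product: 23 6,8-bis-O-TBS ether of the target, via acylketene 21 (not isolated), via siloxy dihydropyranone cycloadduct 22 (not isolated)
Conditions: toluene, 110 °C, 18 added slowly; then PPTS (cat.), CH2Cl2, rt
Reagents that add atoms: none
Why: Heating 18 causes retro-[4+2] loss of acetone to acylketene 21, whose 1-oxadiene adds across the electron-rich C4a=C8a enol ether of 20 in a hetero-Diels–Alder reaction, the ketene carbon bonding to nucleophilic C4a (C4–C4a) and the acyl oxygen to C8a (O1–C8a); cycloadduct 22 then loses trimethylsilanol (C4a–H and C8a–OSiMe3, completed by PPTS) to give the 4-pyranone. The closest known reaction type is the cycloaddition of dioxinone-derived acylketenes with enol ethers, ketene acetals or enamines, which gives 4-pyranones after loss of alcohol or amine. The pyranone of unit A is closed in one asynchronous [4+2] event; if the addition ran stepwise it would be C-acylation at C4a followed by 6-exo-trig attack of the acyl-enolate oxygen on the silyloxocarbenium carbon C8a, giving the same adduct. No lasting stereocentre is made: C4a and C8a of 22 arise cis by suprafacial addition and both become sp2 on elimination, and C5–C8 are not involved. The step needs the C4–C4a/O1–C8a regiochemistry, secured by the position of the enol ether double bond fixed in step 12 and by the polarity match of ketene carbon and enol ether β-carbon, and it needs the β-aryloxy groups at C5 and C7 to survive, which the neutral, base-free thermal conditions should allow. Slow addition of 18 keeps the acylketene dilute so that capture by 20 competes with its dimerisation.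

Step 14
Reactants: 23 6,8-bis-O-TBS ether of the target
Product: 24 (+)-4'-methoxyaquisinenone G
Conditions: HF·pyridine, pyridine, THF, 0 °C to rt
Reagents that add atoms: none
Why: Fluoride-driven cleavage of both secondary silyl ethers under buffered, weakly acidic conditions, which avoid base-mediated epimerisation at C8 (γ to the pyranone carbonyl) and should leave the aryl ethers and both pyranones untouched; no stereocentre is affected.

## Compound list

1 | 5'-bromo-2',4'-dihydroxyacetophenone | CC(=O)c1cc(Br)c(O)cc1O | starting material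
2 | 4'-benzyloxy-5'-bromo-2'-hydroxyacetophenone | CC(=O)c1cc(Br)c(OCc2ccccc2)cc1O | intermediate
3 | ethyl 3-phenylpropanoate | CCOC(=O)CCc1ccccc1 | starting material
4 | 1-(4-benzyloxy-5-bromo-2-hydroxyphenyl)-5-phenylpentane-1,3-dione | O=C(CCc1ccccc1)CC(=O)c1cc(Br)c(OCc2ccccc2)cc1O | intermediate (not isolated)
5 | 7-benzyloxy-6-bromo-2-(2-phenylethyl)-4H-chromen-4-one | O=c1cc(CCc2ccccc2)oc2cc(OCc3ccccc3)c(Br)cc12 | intermediate
6 | 1,2:5,6-di-O-isopropylidene-α-D-glucofuranose (diacetone glucose) | CC1(C)OC[C@@H](O1)[C@H]2O[C@@H]3OC(C)(C)O[C@@H]3[C@H]2O | starting material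
7 | 3-O-[7-benzyloxy-4-oxo-2-(2-phenylethyl)-4H-chromen-6-yl]-1,2:5,6-di-O-isopropylidene-α-D-glucofuranose | CC1(C)OC[C@@H](O1)[C@H]2O[C@@H]3OC(C)(C)O[C@@H]3[C@H]2Oc4cc5c(=O)cc(CCc6ccccc6)oc5cc4OCc7ccccc7 | intermediate
8 | methyl 3-O-[7-benzyloxy-4-oxo-2-(2-phenylethyl)-4H-chromen-6-yl]-α-D-glucopyranoside | CO[C@H]1O[C@H](CO)[C@@H](O)[C@H](Oc2cc3c(=O)cc(CCc4ccccc4)oc3cc2OCc5ccccc5)[C@H]1O | intermediate
9 | methyl 3-O-[7-benzyloxy-4-oxo-2-(2-phenylethyl)-4H-chromen-6-yl]-6-deoxy-6-iodo-α-D-glucopyranoside | CO[C@H]1O[C@H](CI)[C@@H](O)[C@H](Oc2cc3c(=O)cc(CCc4ccccc4)oc3cc2OCc5ccccc5)[C@H]1O | intermediate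
10 | methyl 3-O-[7-benzyloxy-4-oxo-2-(2-phenylethyl)-4H-chromen-6-yl]-2,4-bis-O-TBS-6-deoxy-6-iodo-α-D-glucopyranoside | CO[C@H]1O[C@H](CI)[C@@H](O[Si](C)(C)C(C)(C)C)[C@H](Oc2cc3c(=O)cc(CCc4ccccc4)oc3cc2OCc5ccccc5)[C@H]1O[Si](C)(C)C(C)(C)C | intermediate
11 | methyl 3-O-[7-benzyloxy-4-oxo-2-(2-phenylethyl)-4H-chromen-6-yl]-2,4-bis-O-TBS-6-deoxy-α-D-xylo-hex-5-enopyranoside | CO[C@H]1OC(=C)[C@@H](O[Si](C)(C)C(C)(C)C)[C@H](Oc2cc3c(=O)cc(CCc4ccccc4)oc3cc2OCc5ccccc5)[C@H]1O[Si](C)(C)C(C)(C)C | intermediate
12 | 5-hydroxycyclohexanone with C8a ketone, C4a methylene, 6,8-bis-OTBS and 7-O-(7-benzyloxychromon-6-yl B); 5-OH cis to 6-OTBS, trans to 7-OAr | O=C1C[C@H](O)[C@H](O[Si](C)(C)C(C)(C)C)[C@@H](Oc2cc3c(=O)cc(CCc4ccccc4)oc3cc2OCc5ccccc5)[C@@H]1O[Si](C)(C)C(C)(C)C | intermediate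
13 | phenol of 12 (7'-OH free on chromone B) | O=C1C[C@H](O)[C@H](O[Si](C)(C)C(C)(C)C)[C@@H](Oc2cc3c(=O)cc(CCc4ccccc4)oc3cc2O)[C@@H]1O[Si](C)(C)C(C)(C)C | intermediate
14 | 6,8-bis-O-TBS dioxepine-bridged ketone carrying chromone B (C5–O–C7', C7–O–C6' cis bridge; 6- and 8-OTBS trans to the bridge oxygens) | C1C(=O)[C@@H](O[Si](C)(C)C(C)(C)C)[C@@H]2Oc3cc4c(=O)cc(CCc5ccccc5)oc4cc3O[C@H]1[C@@H]2O[Si](C)(C)C(C)(C)C | intermediate
15 | 2,2,6-trimethyl-4H-1,3-dioxin-4-one | CC1=CC(=O)OC(C)(C)O1 | starting material
16 | 4-methoxybenzyl chloride | COc1ccc(CCl)cc1 | starting material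
17 | lithium dienolate of 15 (6-methylene-4-lithiooxy-1,3-dioxine) | C=C1C=C(O[Li])OC(C)(C)O1 | intermediate (not isolated)
18 | 2,2-dimethyl-6-[2-(4-methoxyphenyl)ethyl]-4H-1,3-dioxin-4-one | COc1ccc(CCC2=CC(=O)OC(C)(C)O2)cc1 | intermediate
19 | lithium enolate (C4a=C8a) of 14 | C1=C(O[Li])[C@@H](O[Si](C)(C)C(C)(C)C)[C@@H]2Oc3cc4c(=O)cc(CCc5ccccc5)oc4cc3O[C@H]1[C@@H]2O[Si](C)(C)C(C)(C)C | intermediate (not isolated)
20 | trimethylsilyl enol ether (C4a=C8a) of 14 | C1=C(O[Si](C)(C)C)[C@@H](O[Si](C)(C)C(C)(C)C)[C@@H]2Oc3cc4c(=O)cc(CCc5ccccc5)oc4cc3O[C@H]1[C@@H]2O[Si](C)(C)C(C)(C)C | intermediate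
21 | 5-(4-methoxyphenyl)-3-oxopent-1-en-1-one (acylketene) | COc1ccc(CCC(=O)C=C=O)cc1 | intermediate (not isolated)
22 | [4+2] adduct: 8a-trimethylsiloxy-4a,8a-dihydro-4-pyranone fused to the bridged carbocycle (C4a/C8a cis; face of addition left open, both centres are lost) | COc1ccc(CCC2=CC(=O)C3C(O2)(O[Si](C)(C)C)[C@@H](O[Si](C)(C)C(C)(C)C)[C@@H]4Oc5cc6c(=O)cc(CCc7ccccc7)oc6cc5O[C@H]3[C@@H]4O[Si](C)(C)C(C)(C)C)cc1 | intermediate (not isolated)
23 | 6,8-bis-O-TBS ether of the target | COc1ccc(CCc2cc(=O)c3c(o2)[C@@H](O[Si](C)(C)C(C)(C)C)[C@@H]2Oc4cc5c(=O)cc(CCc6ccccc6)oc5cc4O[C@H]3[C@@H]2O[Si](C)(C)C(C)(C)C)cc1 | intermediate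
24 | (+)-4'-methoxyaquisinenone G | COc1ccc(CCc2cc(=O)c3c(o2)[C@@H](O)[C@@H]2Oc4cc5c(=O)cc(CCc6ccccc6)oc5cc4O[C@H]3[C@@H]2O)cc1 | target

## Step count and risks

Total step count: 14. Longest linear sequence: 13 steps (steps 1–10, 12, 13, 14 from compound 1); step 11 is a one-step side branch.

Steps most likely to fail:

1. Step 13. The hindered, trisubstituted enol ether may trap the acylketene too slowly, so that ketene dimerisation, protodesilylation of 20 or thermal loss of the allylic C5 aryloxide takes over. Fallback (stepwise aldol, oxidation, cycloisomerisation; sets out from 14, returns at 23): ketone 14 is converted with LiN(iPr)2 in THF at −78 °C into lithium enolate 19, which is added to 5-(4-methoxyphenyl)pent-2-ynal F1 (from purchasable 4-(4-methoxyphenyl)but-1-yne, n-BuLi then DMF) to give the propargylic aldol adduct F2. Dess–Martin periodinane buffered with NaHCO3 oxidises it to the 2-alkynoyl ketone F3 (enolised 1,3-diketone). Catalytic AgOTf in CH2Cl2 then promotes 6-endo-dig addition of the C8a enol oxygen to the ynone, giving pyranone 23.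

2. Step 12. The lithium enolate may expel the C5 aryloxide (E1cB opening of the dioxepine) before silicon capture, or the amide base may metalate the CH2 next to C2' of chromone B. Fallback (boron-mediated aldol in place of the silyl enol ether; sets out from 14, returns at 23): ketone 14 is enolised with (c-C6H11)2BCl and Et3N in Et2O at −78 to 0 °C to the covalent dicyclohexylboron enolate F4, formed on the less hindered C4a side with only a weak amine base present. Aldol addition to the ynal F1 at −78 °C and a pH 7 buffer work-up give the adduct F2, which is carried on through the ynone F3 to 23 as in the fallback for step 13.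

3. Step 10. Activation of the β-hydroxy ketone may lead to dehydration to the enone instead of substitution, or the reactive ring-flipped conformer may be too little populated and intermolecular etherification may compete. Fallback (deliberate elimination, then conjugate addition; sets out from 13, returns at 14): 13 is treated with trifluoroacetic anhydride and Et3N in CH2Cl2 at 0 °C to give the bis(trifluoroacetate) F5, which loses trifluoroacetic acid in the same flask to the enone aryl trifluoroacetate F6. Methanol–NaHCO3 work-up frees the phenol, giving the enone phenol F7. Catalytic Et3N (or camphorsulfonic acid) in CH2Cl2 then closes the dioxepine by intramolecular oxa-Michael addition of the 7'-phenol to C5; the tether allows only the cis-bridged adduct, which is 14.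

Further compounds

F1 | step 13 | 5-(4-methoxyphenyl)pent-2-ynal | COc1ccc(CCC#CC=O)cc1
F2 | step 13 | aldol adduct of 14 at C4a with F1 (C4a and carbinol configuration not fixed, both lost later) | COc1ccc(CCC#CC(O)C2C(=O)[C@@H](O[Si](C)(C)C(C)(C)C)[C@@H]3Oc4cc5c(=O)cc(CCc6ccccc6)oc5cc4O[C@H]2[C@@H]3O[Si](C)(C)C(C)(C)C)cc1
F3 | step 13 | 4a-[5-(4-methoxyphenyl)pent-2-ynoyl] derivative of ketone 14 (drawn as diketone) | COc1ccc(CCC#CC(=O)C2C(=O)[C@@H](O[Si](C)(C)C(C)(C)C)[C@@H]3Oc4cc5c(=O)cc(CCc6ccccc6)oc5cc4O[C@H]2[C@@H]3O[Si](C)(C)C(C)(C)C)cc1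
F4 | step 12 | dicyclohexylboron enolate (C4a=C8a) of 14 | C1=C(OB(C7CCCCC7)C8CCCCC8)[C@@H](O[Si](C)(C)C(C)(C)C)[C@@H]2Oc3cc4c(=O)cc(CCc5ccccc5)oc4cc3O[C@H]1[C@@H]2O[Si](C)(C)C(C)(C)C
F5 | step 10 | bis(trifluoroacetate) of 13 (5-O and 7'-O) | O=C1C[C@H](OC(=O)C(F)(F)F)[C@H](O[Si](C)(C)C(C)(C)C)[C@@H](Oc2cc3c(=O)cc(CCc4ccccc4)oc3cc2OC(=O)C(F)(F)F)[C@@H]1O[Si](C)(C)C(C)(C)C
F6 | step 10 | cyclohexenone (C4a=C5) with 7'-O-trifluoroacetate | O=C1C=C[C@H](O[Si](C)(C)C(C)(C)C)[C@@H](Oc2cc3c(=O)cc(CCc4ccccc4)oc3cc2OC(=O)C(F)(F)F)[C@@H]1O[Si](C)(C)C(C)(C)C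
F7 | step 10 | cyclohexenone (C4a=C5) with free 7'-phenol | O=C1C=C[C@H](O[Si](C)(C)C(C)(C)C)[C@@H](Oc2cc3c(=O)cc(CCc4ccccc4)oc3cc2O)[C@@H]1O[Si](C)(C)C(C)(C)C
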